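**Retrosynthetic overview** (halimane locants: ring A = C1–C5 + C10, ring B = C5–C10, side chain C11–C16, ester carbon C18)
1. Target ⇐ vinyl diene 14: side-chain triol by asymmetric epoxidation and anti-opening, then acetylation; C18 ester by oxidative cleavage of a C4 vinyl group.
2. Ring A is closed last, through C1=C10, by ring-closing carbonyl–olefin metathesis of the ring-B C10 ketone with the isopropylidene end of a geraniol-derived chain on C4 (acetone leaves).
3. C4–C5 (quaternary C4, tertiary C5) ⇐ [3,3] Claisen rearrangement of the geranyl enol ether of the ring-B ketone; geraniol supplies C1–C4, C18 and C19.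
4. Ring B (C8, quaternary C9) is carried from 2-methylcyclohex-2-enone: asymmetric conjugate methylation, then Mukaiyama–Michael addition.
5. Enabling feature: C10 sits between the quaternary C9 and the C5 methine, so a ring-B C10 ketone enolises only toward C5, and its carbonyl carbon is five bonds (C10–C5–C4–C3–C2–C1) from the olefinic C1 of a chain on C4; the trisubstituted C1=C10 alkene is the retron of a ketone/isopropylidene metathesis.

Key step: step 6

Remark: the phosphoramidite antipode in step 1 is taken to be the one that gives the (R)-configured C8; if the sense of induction is opposite, the other antipode is used.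

Step 1
Reactants: 1 2-methylcyclohex-2-en-1-one
Product: 3 trimethyl{[(3R)-2,3-dimethylcyclohex-1-en-1-yl]oxy}silane, via aluminium enolate 2 (not isolated)
Conditions: Me3Al, Cu(O2CC4H3S) (copper thiophene-2-carboxylate, cat.), (R,S,S)-O,O'-(1,1'-binaphthyl-2,2'-diyl)-N,N-bis(1-phenylethyl)phosphoramidite (cat.), Et2O, −30 °C; then Me3SiOTf, −30 to 0 °C
Reagents that add atoms: trimethylaluminium, C[Al](C)C; trimethylsilyl trifluoromethanesulfonate, C[Si](C)(C)OS(=O)(=O)C(F)(F)F
Why: Copper-catalysed asymmetric conjugate addition of a trialkylaluminium to a 2-substituted cyclohexenone is a known reaction type in which the chiral copper–phosphoramidite complex selects the enone face and so sets C8 as (R), and O-silylation of the aluminium enolate fixes the tetrasubstituted C9=C10 enol ether for the next bond.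

Step 2
Reactants: 3 trimethyl{[(3R)-2,3-dimethylcyclohex-1-en-1-yl]oxy}silane; 4 but-3-en-2-one
Product: 5 (2S,3R)-2,3-dimethyl-2-(3-oxobutyl)cyclohexan-1-one
Conditions: TiCl4, CH2Cl2, −78 °C; aq. K2CO3
Reagents that add atoms: but-3-en-2-one (4), CC(=O)C=C
Why: Mukaiyama–Michael addition, in which the TiCl4-activated enone is attacked by C9 on the face anti to the C8 methyl group (held pseudoaxial by allylic strain with the C9 methyl), which should set the quaternary C9 as (S) with the two methyl groups cis.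

Step 3
Reactants: 5 (2S,3R)-2,3-dimethyl-2-(3-oxobutyl)cyclohexan-1-one; 6 trimethyl phosphonoacetate
Product: 7 methyl (2E)-5-[(1S,2R)-1,2-dimethyl-6-oxocyclohexyl]-3-methylpent-2-enoate
Conditions: NaH, THF, 0 to 23 °C; chromatographic removal of the minor (Z)-isomer
Reagents that add atoms: trimethyl phosphonoacetate (6), COC(=O)CP(=O)(OC)OC
Why: Horner–Wadsworth–Emmons olefination, in which the unhindered methyl ketone reacts while the C10 ketone next to the quaternary C9 stays untouched and the stabilised phosphonate anion should favour the (E)-trisubstituted enoate.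

Step 4
Reactants: 7 methyl (2E)-5-[(1S,2R)-1,2-dimethyl-6-oxocyclohexyl]-3-methylpent-2-enoate
Product: 9 methyl (2E)-5-[(1S,6R)-2-methoxy-1,6-dimethylcyclohex-2-en-1-yl]-3-methylpent-2-enoate, via dimethyl ketal 8 (not isolated)
Conditions: HC(OMe)3, MeOH, TsOH (cat.), 50 °C; then toluene, 110 °C, distillation of MeOH
Reagents that add atoms: trimethyl orthoformate, COC(OC)OC; methanol, CO
Why: Acid-catalysed ketalisation with an orthoester followed by thermal loss of methanol; because C9 is quaternary the enol ether can form only toward C5, which puts the C5=C10 double bond where the Claisen rearrangement needs it.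

Step 5
Reactants: 9 methyl (2E)-5-[(1S,6R)-2-methoxy-1,6-dimethylcyclohex-2-en-1-yl]-3-methylpent-2-enoate; 10 geraniol
Product: 12 methyl (2E)-5-{(1S,2R,5S)-5-[(3R)-3,7-dimethylocta-1,6-dien-3-yl]-1,2-dimethyl-6-oxocyclohexyl}-3-methylpent-2-enoate, via geranyl enol ether 11 (not isolated)
Conditions: geraniol (3 equiv), EtCO2H (cat.), xylenes, 140 °C, continuous removal of MeOH
Reagents that add atoms: geraniol (10), CC(C)=CCC/C(C)=C/CO
Why: Ketal-exchange Claisen rearrangement ([3,3]-sigmatropic), in which acid-catalysed alcohol exchange gives geranyl enol ether 11, which should rearrange through a chair transition state on the ring-B face anti to the pseudoaxial C9 methyl group, the (E)-geometry of geraniol placing the long chain pseudo-equatorial and its methyl pseudo-axial, so that the quaternary C4 (R) and the tertiary C5 (S) form together in the configuration of the target.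

Step 6
Reactants: 12 methyl (2E)-5-{(1S,2R,5S)-5-[(3R)-3,7-dimethylocta-1,6-dien-3-yl]-1,2-dimethyl-6-oxocyclohexyl}-3-methylpent-2-enoate
Product: 14 methyl (2E)-5-[(1S,2R,4aS,5R)-5-ethenyl-1,2,5-trimethyl-1,2,3,4,4a,5,6,7-octahydronaphthalen-1-yl]-3-methylpent-2-enoate, via oxetane 13 (not isolated)
Conditions: FeCl3 (10 mol %), ClCH2CH2Cl, 23 °C
Reagents that add atoms: none
Why: Proposed new method: FeCl3 bound to the C10 ketone oxygen makes the carbonyl carbon electrophilic enough to be attacked by C1 of the electron-rich isopropylidene olefin (asynchronous [2+2], positive charge developing on the tertiary CMe2 carbon), giving the cis-fused oxetane 13, which undergoes Lewis-acid-assisted retro-[2+2] in the other sense to release acetone and the C1=C10 alkene. The closest known reaction type is the FeCl3-catalysed ring-closing carbonyl–olefin metathesis of aryl and simple aliphatic ketones carrying isopropylidene olefins; it has not been shown for a doubly α-branched cyclohexanone closing a fused six-membered ring beside an enolisable stereocentre, hence the label. Ring A closes in a 6-exo-trig mode at the carbonyl carbon (C1 to C10, the CMe2 carbon staying outside the new carbocycle), helped by the Thorpe–Ingold effect of the quaternary C4 and by the equatorial position of the C4 chain at C5. No lasting stereocentre is created, since the oxetane carbons C1 and C10 end sp2 and C4, C5, C8 and C9 are spectators. The step needs chemoselectivity (only the trisubstituted isopropylidene is nucleophilic enough, the monosubstituted vinyl group and the electron-poor enoate are not, and the ester carbonyl does not take part), oxetane fragmentation in preference to a carbonyl-ene collapse, and retention of C5. The substrate secures these in that the quaternary C9 leaves C5–H as the only enolisable hydrogen (tertiary and shielded by the quaternary C4), and the low catalyst loading at ambient temperature limits acid-induced alkene migration.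

Step 7
Reactants: 14 methyl (2E)-5-[(1S,2R,4aS,5R)-5-ethenyl-1,2,5-trimethyl-1,2,3,4,4a,5,6,7-octahydronaphthalen-1-yl]-3-methylpent-2-enoate
Product: 15 (2E)-5-[(1S,2R,4aS,5R)-5-ethenyl-1,2,5-trimethyl-1,2,3,4,4a,5,6,7-octahydronaphthalen-1-yl]-3-methylpent-2-en-1-ol
Conditions: i-Bu2AlH, CH2Cl2, −78 °C; aq. KNaC4H4O6 (potassium sodium tartrate)
Reagents that add atoms: none
Why: DIBAL-H 1,2-reduction of the conjugated methyl ester, the only carbonyl group left, should give the (E)-allylic alcohol without touching the three C=C bonds.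

Step 8
Reactants: 15 (2E)-5-[(1S,2R,4aS,5R)-5-ethenyl-1,2,5-trimethyl-1,2,3,4,4a,5,6,7-octahydronaphthalen-1-yl]-3-methylpent-2-en-1-ol
Product: 16 [(2S,3S)-3-{2-[(1S,2R,4aS,5R)-5-ethenyl-1,2,5-trimethyl-1,2,3,4,4a,5,6,7-octahydronaphthalen-1-yl]ethyl}-3-methyloxiran-2-yl]methanol
Conditions: Ti(OiPr)4 (cat.), L-(+)-diethyl tartrate (cat.), t-BuOOH, 4 Å molecular sieves, CH2Cl2, −20 °C
Reagents that add atoms: tert-butyl hydroperoxide, CC(C)(C)OO
Why: Sharpless asymmetric epoxidation, in which the titanium–L-(+)-tartrate complex delivers oxygen to one face of the (E)-allylic alcohol under reagent control (C13 S, C14 S), and only this alkene reacts because the vinyl and ring alkenes carry no hydroxyl group to bind titanium.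

Step 9
Reactants: 16 [(2S,3S)-3-{2-[(1S,2R,4aS,5R)-5-ethenyl-1,2,5-trimethyl-1,2,3,4,4a,5,6,7-octahydronaphthalen-1-yl]ethyl}-3-methyloxiran-2-yl]methanol
Product: 17 (2S,3R)-5-[(1S,2R,4aS,5R)-5-ethenyl-1,2,5-trimethyl-1,2,3,4,4a,5,6,7-octahydronaphthalen-1-yl]-3-methylpentane-1,2,3-triol
Conditions: HClO4 (cat.), THF/H2O, 0 °C
Reagents that add atoms: water, O
Why: Acid-catalysed epoxide hydrolysis, in which water attacks the protonated epoxide at the tertiary C13 with inversion (borderline SN2) while the C14–O bond is kept, which should turn the (13S,14S)-epoxide into the anti-triol with C13 R and C14 S.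

Step 10
Reactants: 17 (2S,3R)-5-[(1S,2R,4aS,5R)-5-ethenyl-1,2,5-trimethyl-1,2,3,4,4a,5,6,7-octahydronaphthalen-1-yl]-3-methylpentane-1,2,3-triol
Product: 18 (2S,3R)-5-[(1S,2R,4aS,5R)-5-ethenyl-1,2,5-trimethyl-1,2,3,4,4a,5,6,7-octahydronaphthalen-1-yl]-3-hydroxy-3-methylpentane-1,2-diyl diacetate
Conditions: Ac2O, pyridine, DMAP (cat.), CH2Cl2, 0 to 23 °C
Reagents that add atoms: acetic anhydride, CC(=O)OC(C)=O
Why: Acylation of the primary C15 and secondary C14 hydroxyl groups with acetic anhydride/pyridine, the tertiary C13 alcohol being too hindered to react under these conditions.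

Step 11
Reactants: 18 (2S,3R)-5-[(1S,2R,4aS,5R)-5-ethenyl-1,2,5-trimethyl-1,2,3,4,4a,5,6,7-octahydronaphthalen-1-yl]-3-hydroxy-3-methylpentane-1,2-diyl diacetate
Product: 20 (2S,3R)-5-[(1S,2R,4aR,5S)-5-formyl-1,2,5-trimethyl-1,2,3,4,4a,5,6,7-octahydronaphthalen-1-yl]-3-hydroxy-3-methylpentane-1,2-diyl diacetate, via vicinal diol 19 (not isolated)
Conditions: OsO4 (cat.), NaIO4, 2,6-lutidine, dioxane/H2O, 23 °C
Reagents that add atoms: osmium tetroxide, O=[Os](=O)(=O)=O; sodium periodate, [Na+].[O-]I(=O)(=O)=O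
Why: Lemieux–Johnson oxidative cleavage, in which OsO4 should dihydroxylate the exposed monosubstituted vinyl group faster than the trisubstituted C1=C10 alkene shielded by the quaternary C9 and the ring fusion, and periodate cleaves diol 19 to the C18 aldehyde (no other free 1,2-diol is present).

Step 12
Reactants: 20 (2S,3R)-5-[(1S,2R,4aR,5S)-5-formyl-1,2,5-trimethyl-1,2,3,4,4a,5,6,7-octahydronaphthalen-1-yl]-3-hydroxy-3-methylpentane-1,2-diyl diacetate
Product: 21 (1S,5S,6R,8aR)-5-[(3R,4S)-4,5-bis(acetyloxy)-3-hydroxy-3-methylpentyl]-1,5,6-trimethyl-1,2,3,5,6,7,8,8a-octahydronaphthalene-1-carboxylic acid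
Conditions: NaClO2, NaH2PO4, 2-methyl-2-butene, t-BuOH/H2O, 23 °C
Reagents that add atoms: sodium chlorite, [Na+].[O-]Cl=O
Why: Pinnick oxidation of the non-enolisable neopentyl aldehyde to the acid, with 2-methyl-2-butene scavenging hypochlorous acid so that the ring alkene is not chlorinated.

Step 13
Reactants: 21 (1S,5S,6R,8aR)-5-[(3R,4S)-4,5-bis(acetyloxy)-3-hydroxy-3-methylpentyl]-1,5,6-trimethyl-1,2,3,5,6,7,8,8a-octahydronaphthalene-1-carboxylic acid
Product: 22 methyl (1S,5S,6R,8aR)-5-[(3R,4S)-4,5-bis(acetyloxy)-3-hydroxy-3-methylpentyl]-1,5,6-trimethyl-1,2,3,5,6,7,8,8a-octahydronaphthalene-1-carboxylate (target)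
Conditions: Me3SiCHN2, MeOH/toluene, 0 °C
Reagents that add atoms: (trimethylsilyl)diazomethane, C[Si](C)(C)C=[N+]=[N-]
Why: Esterification of the hindered tertiary carboxylic acid by O-methylation with diazomethane formed in situ from Me3SiCHN2 and methanol, conditions under which the acetates and the tertiary alcohol are inert.

**Compound list**
1 | 2-methylcyclohex-2-en-1-one | CC1=CCCCC1=O | starting material
2 | dimethylaluminium (3R)-2,3-dimethylcyclohex-1-en-1-olate | C[C@@H]1CCCC(O[Al](C)C)=C1C | intermediate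
3 | trimethyl{[(3R)-2,3-dimethylcyclohex-1-en-1-yl]oxy}silane | C[C@@H]1CCCC(O[Si](C)(C)C)=C1C | intermediate
4 | but-3-en-2-one (methyl vinyl ketone) | CC(=O)C=C | starting material
5 | (2S,3R)-2,3-dimethyl-2-(3-oxobutyl)cyclohexan-1-one | O=C1CCC[C@@H](C)[C@]1(C)CCC(C)=O | intermediate
6 | trimethyl phosphonoacetate | COC(=O)CP(=O)(OC)OC | starting material
7 | methyl (2E)-5-[(1S,2R)-1,2-dimethyl-6-oxocyclohexyl]-3-methylpent-2-enoate | O=C1CCC[C@@H](C)[C@]1(C)CC/C(C)=C/C(=O)OC | intermediate
8 | methyl (2E)-5-[(1S,6R)-2,2-dimethoxy-1,6-dimethylcyclohexyl]-3-methylpent-2-enoate | COC1(OC)CCC[C@@H](C)[C@]1(C)CC/C(C)=C/C(=O)OC | intermediate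
9 | methyl (2E)-5-[(1S,6R)-2-methoxy-1,6-dimethylcyclohex-2-en-1-yl]-3-methylpent-2-enoate | COC1=CCC[C@@H](C)[C@]1(C)CC/C(C)=C/C(=O)OC | intermediate
10 | geraniol, (2E)-3,7-dimethylocta-2,6-dien-1-ol | CC(C)=CCC/C(C)=C/CO | starting material
11 | methyl (2E)-5-[(1S,6R)-2-{[(2E)-3,7-dimethylocta-2,6-dien-1-yl]oxy}-1,6-dimethylcyclohex-2-en-1-yl]-3-methylpent-2-enoate | CC(C)=CCC/C(C)=C/COC1=CCC[C@@H](C)[C@]1(C)CC/C(C)=C/C(=O)OC | intermediate
12 | methyl (2E)-5-{(1S,2R,5S)-5-[(3R)-3,7-dimethylocta-1,6-dien-3-yl]-1,2-dimethyl-6-oxocyclohexyl}-3-methylpent-2-enoate | C=C[C@@](C)(CCC=C(C)C)[C@@H]1CC[C@@H](C)[C@](C)(CC/C(C)=C/C(=O)OC)C1=O | intermediate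
13 | tricyclic oxetane from 12 (four-membered ring C10–O–CMe2–C1 fused to ring A; configuration at C1 and C10 not assigned) | C=C[C@@]1(C)CCC2C(C)(C)OC23[C@H]1CC[C@@H](C)[C@]3(C)CC/C(C)=C/C(=O)OC | intermediate
14 | methyl (2E)-5-[(1S,2R,4aS,5R)-5-ethenyl-1,2,5-trimethyl-1,2,3,4,4a,5,6,7-octahydronaphthalen-1-yl]-3-methylpent-2-enoate | C=C[C@@]1(C)CCC=C2[C@H]1CC[C@@H](C)[C@]2(C)CC/C(C)=C/C(=O)OC | intermediate
15 | (2E)-5-[(1S,2R,4aS,5R)-5-ethenyl-1,2,5-trimethyl-1,2,3,4,4a,5,6,7-octahydronaphthalen-1-yl]-3-methylpent-2-en-1-ol | C=C[C@@]1(C)CCC=C2[C@H]1CC[C@@H](C)[C@]2(C)CC/C(C)=C/CO | intermediate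
16 | [(2S,3S)-3-{2-[(1S,2R,4aS,5R)-5-ethenyl-1,2,5-trimethyl-1,2,3,4,4a,5,6,7-octahydronaphthalen-1-yl]ethyl}-3-methyloxiran-2-yl]methanol | C=C[C@@]1(C)CCC=C2[C@H]1CC[C@@H](C)[C@]2(C)CC[C@]3(C)O[C@H]3CO | intermediate
17 | (2S,3R)-5-[(1S,2R,4aS,5R)-5-ethenyl-1,2,5-trimethyl-1,2,3,4,4a,5,6,7-octahydronaphthalen-1-yl]-3-methylpentane-1,2,3-triol | C=C[C@@]1(C)CCC=C2[C@H]1CC[C@@H](C)[C@]2(C)CC[C@@](C)(O)[C@H](CO)O | intermediate
18 | (2S,3R)-5-[(1S,2R,4aS,5R)-5-ethenyl-1,2,5-trimethyl-1,2,3,4,4a,5,6,7-octahydronaphthalen-1-yl]-3-hydroxy-3-methylpentane-1,2-diyl diacetate | C=C[C@@]1(C)CCC=C2[C@H]1CC[C@@H](C)[C@]2(C)CC[C@@](C)(O)[C@H](COC(C)=O)OC(C)=O | intermediate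
19 | (2S,3R)-5-[(1S,2R,4aR,5S)-5-(1,2-dihydroxyethyl)-1,2,5-trimethyl-1,2,3,4,4a,5,6,7-octahydronaphthalen-1-yl]-3-hydroxy-3-methylpentane-1,2-diyl diacetate (carbinol configuration not assigned) | OCC(O)[C@@]1(C)CCC=C2[C@H]1CC[C@@H](C)[C@]2(C)CC[C@@](C)(O)[C@H](COC(C)=O)OC(C)=O | intermediate
20 | (2S,3R)-5-[(1S,2R,4aR,5S)-5-formyl-1,2,5-trimethyl-1,2,3,4,4a,5,6,7-octahydronaphthalen-1-yl]-3-hydroxy-3-methylpentane-1,2-diyl diacetate | O=C[C@@]1(C)CCC=C2[C@H]1CC[C@@H](C)[C@]2(C)CC[C@@](C)(O)[C@H](COC(C)=O)OC(C)=O | intermediate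
21 | (1S,5S,6R,8aR)-5-[(3R,4S)-4,5-bis(acetyloxy)-3-hydroxy-3-methylpentyl]-1,5,6-trimethyl-1,2,3,5,6,7,8,8a-octahydronaphthalene-1-carboxylic acid | OC(=O)[C@@]1(C)CCC=C2[C@H]1CC[C@@H](C)[C@]2(C)CC[C@@](C)(O)[C@H](COC(C)=O)OC(C)=O | intermediate
22 | methyl (1S,5S,6R,8aR)-5-[(3R,4S)-4,5-bis(acetyloxy)-3-hydroxy-3-methylpentyl]-1,5,6-trimethyl-1,2,3,5,6,7,8,8a-octahydronaphthalene-1-carboxylate (CNP0238486.2) | COC(=O)[C@@]1(C)CCC=C2[C@H]1CC[C@@H](C)[C@]2(C)CC[C@@](C)(O)[C@H](COC(C)=O)OC(C)=O | target

**Total step count:** 13. **Longest linear sequence:** 13 steps (1 → 22).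

**Steps most likely to fail**

1. Step 6 (carries the label). After the C1–C10 bond has formed, the intermediate may lose a proton (carbonyl-ene collapse to a tertiary homoallylic alcohol) instead of fragmenting. The Lewis acid may also enolise the ketone and scramble C5, or move the new alkene into the tetrasubstituted C5=C10 position. Fallback with known chemistry: starting from 12, chemoselective ozonolysis of the most electron-rich alkene, the isopropylidene (O3, CH2Cl2, pyridine, −78 °C, then Me2S), should give keto aldehyde F1 with the vinyl group and the enoate intact. Intramolecular McMurry coupling of the aldehyde with the C10 ketone (TiCl3(DME)1.5, Zn–Cu couple, DME, reflux, slow addition) should then close ring A and return to the route at 14.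

2. Step 5. Alcohol exchange at the hindered C10 may be slow, and the acid may ionise the geranyl unit, leading to unrearranged C-geranylation or decomposition of geraniol. Prolonged heating with acid may also erode C5 by enolisation. Fallback: starting from 7, kinetic enolisation toward C5 and triflation (KN(SiMe3)2, PhNTf2, THF, −78 °C) should give enol triflate F2. Miyaura borylation (PdCl2(dppf), B2pin2, KOAc, dioxane, 80 °C) should give alkenyl boronate F3. Chan–Lam-type coupling of F3 with geraniol (Cu(OAc)2, Et3N, 4 Å molecular sieves, CH2Cl2, air, 23 °C) should give geranyl enol ether 11 without acid; 11 is isolated and rearranged thermally under neutral conditions (xylenes, 140 °C), returning to the route at 12.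

3. Step 9. Carbocation character at the tertiary C13 may cause partial loss of stereospecificity, and the ring alkene may take part in cation–olefin cyclisation under acid. Fallback: starting from 15, Sharpless epoxidation with D-(−)-diethyl tartrate should give the diastereomeric epoxy alcohol F4 (C13 R, C14 R). Aqueous NaOH in t-BuOH at 75 °C should then induce Payne rearrangement (inversion at C14, C13 retained) to terminal epoxide F5, not isolated, which hydroxide opens at the primary C15; this all-SN2 path should reach the same (13R,14S)-triol and returns to the route at 17.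

**Further compounds**
F1 | step 6 | methyl (2E)-5-{(1S,2R,5S)-1,2-dimethyl-5-[(3R)-3-methyl-6-oxohex-1-en-3-yl]-6-oxocyclohexyl}-3-methylpent-2-enoate | C=C[C@@](C)(CCC=O)[C@@H]1CC[C@@H](C)[C@](C)(CC/C(C)=C/C(=O)OC)C1=O
F2 | step 5 | methyl (2E)-5-[(1S,6R)-1,6-dimethyl-2-{[(trifluoromethyl)sulfonyl]oxy}cyclohex-2-en-1-yl]-3-methylpent-2-enoate | O=S(=O)(OC1=CCC[C@@H](C)[C@]1(C)CC/C(C)=C/C(=O)OC)C(F)(F)F
F3 | step 5 | methyl (2E)-5-[(1S,6R)-1,6-dimethyl-2-(4,4,5,5-tetramethyl-1,3,2-dioxaborolan-2-yl)cyclohex-2-en-1-yl]-3-methylpent-2-enoate | CC1(C)OB(OC1(C)C)C2=CCC[C@@H](C)[C@]2(C)CC/C(C)=C/C(=O)OC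
F4 | step 9 | [(2R,3R)-3-{2-[(1S,2R,4aS,5R)-5-ethenyl-1,2,5-trimethyl-1,2,3,4,4a,5,6,7-octahydronaphthalen-1-yl]ethyl}-3-methyloxiran-2-yl]methanol | C=C[C@@]1(C)CCC=C2[C@H]1CC[C@@H](C)[C@]2(C)CC[C@@]3(C)O[C@@H]3CO
F5 | step 9 | (2R)-4-[(1S,2R,4aS,5R)-5-ethenyl-1,2,5-trimethyl-1,2,3,4,4a,5,6,7-octahydronaphthalen-1-yl]-2-[(2S)-oxiran-2-yl]butan-2-ol | C=C[C@@]1(C)CCC=C2[C@H]1CC[C@@H](C)[C@]2(C)CC[C@@](C)(O)[C@@H]3CO3
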